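The trans pair on the dihydrofuran ring (O1, C2, C3, C3a, C7a), veratryl on C2 and C9 on C3, is traced back to a cyclopropane in which C9 bridges C2 and C3 on one face. One enantioselective carbene transfer from ethyl diazoacetate to the C2=C3 bond of a flat, 2,3-unsubstituted benzofuran forms C3–C9 and a temporary C2–C9 bond, closes the three-membered ring and fixes C3. Veratrole then displaces C9 from C2 on the opposite face; the carboxyl carbon is later exchanged for hydroxyl. The precursor is 5-bromobenzofuran-7-yl mesylate: bromide for the acrylate, mesylate masking O7, both deactivating the benzo ring.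

Key step: step 5

Atom labels: O1, C2, C3 and C3a–C7a follow benzofuran numbering. C9 is the carbene carbon.

Assumption: the (S,S)-t-Bu-box/Cu(I) carbene is taken to give the (1S,1aS,6bR) adduct, by analogy with the sense it shows with furans. Both ligand antipodes are commercial, so the other one is used if the sense proves opposite.

Design remark: the carbene carries a primary (ethyl) ester. A tertiary ester would ionise under the Lewis acid of step 6. Once the veratryl group is on C2, a tertiary ester could also be lost by dealkylative γ-lactonisation onto C2. The ethyl ester is removed by mild hydroxide, which the aryl mesylate survives.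

Step 1
Reactants: 1 5-bromo-2-hydroxy-3-methoxybenzaldehyde; 2 ethyl bromoacetate
Product: 4 2-(4-bromo-2-formyl-6-methoxyphenoxy)acetic acid, via ethyl ester 3 (not isolated)
Conditions: K2CO3, DMF, 50 °C; then 2 M aq NaOH, rt; 1 M HCl
Reagents that add atoms: ethyl bromoacetate, BrCC(=O)OCC; sodium hydroxide, [Na+].[OH-]
Why: Williamson alkylation of the acidic, aldehyde-conjugated phenoxide by a primary α-bromo ester, followed by in-flask saponification of the unhindered ester, should give the aryloxyacetic acid; no stereocentre is involved.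

Step 2
Reactants: 4 2-(4-bromo-2-formyl-6-methoxyphenoxy)acetic acid
Product: 5 5-bromo-7-methoxybenzofuran
Conditions: Ac2O, NaOAc, AcOH, reflux
Reagents that add atoms: none
Why: This is the Perkin-type (Rössing) cyclisation of an o-formylaryloxyacetic acid, in which the mixed anhydride enolises, adds intramolecularly to the aldehyde and loses CO2 and water, giving the 2,3-unsubstituted benzofuran directly without a separate decarboxylation.

Step 3
Reactants: 5 5-bromo-7-methoxybenzofuran
Product: 6 5-bromobenzofuran-7-ol
Conditions: BBr3, CH2Cl2, −78 → 0 °C; H2O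
Reagents that add atoms: none
Why: Lewis-acid aryl methyl ether cleavage applies here, since boron binds the only basic ether oxygen and bromide removes the methyl group by SN2, while the bromine-deactivated benzofuran should tolerate the low-temperature conditions.

Step 4
Reactants: 6 5-bromobenzofuran-7-ol
Product: 7 5-bromobenzofuran-7-yl methanesulfonate
Conditions: MsCl, Et3N, CH2Cl2, 0 °C
Reagents that add atoms: methanesulfonyl chloride, CS(=O)(=O)Cl
Why: O-sulfonylation of the only nucleophilic site should give a mesylate that withstands Lewis acid, radicals, Pd/P(o-tol)3 and cold LiOH but falls to warm NaOH at the end.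

Step 5
Reactants: 7 5-bromobenzofuran-7-yl methanesulfonate; 8 ethyl diazoacetate
Product: 9 ethyl (1S,1aS,6bR)-5-bromo-3-(methylsulfonyloxy)-1a,6b-dihydro-1H-cyclopropa[b][1]benzofuran-1-carboxylate (exo ester, cis ring fusion)
Conditions: CuOTf·½PhMe (3 mol %), (S,S)-t-Bu-box (3.6 mol %), CH2Cl2, 0 °C → rt, 8 (3 equiv) by syringe pump over 12 h; recrystallise
Reagents that add atoms: ethyl diazoacetate, CCOC(=O)C=[N+]=[N-]
Why: The copper(I) bis(oxazoline) complex expels N2 from 8 to give an electrophilic copper carbene, to which the localised, enol-ether-like C2=C3 π bond of 7 adds in a concerted but asynchronous [2+1] fashion. The closest known reaction type is the Cu-, Rh- or haem-catalysed enantioselective cyclopropanation of furans and benzofurans with diazoacetates. The three-membered ring is closed intermolecularly by suprafacial delivery of one carbon (C9) to both alkene termini, so the ring fusion can only be cis. C3 and C2 (C6b and C1a of the adduct) are set together by the choice of benzofuran face, which the tert-butyl groups of the C2-symmetric ligand enforce, while C9 takes the exo geometry because the ester avoids the benzo ring during the approach; this third centre is erased later. The step needs facial selectivity, chemoselectivity for the furan bond over Büchner ring expansion or C–H insertion, and carbene capture that is faster than carbene dimerisation. Bromide and mesylate deactivate the benzo ring and leave C2=C3 as the only nucleophilic π bond, both of its carbons carry only hydrogen, and slow addition of 8 keeps the diazo concentration low.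

Step 6
Reactants: 9 ethyl (1S,1aS,6bR)-5-bromo-3-(methylsulfonyloxy)-1a,6b-dihydro-1H-cyclopropa[b][1]benzofuran-1-carboxylate; 10 1,2-dimethoxybenzene (veratrole)
Product: 11 ethyl 2-[(2R,3R)-5-bromo-2-(3,4-dimethoxyphenyl)-7-(methylsulfonyloxy)-2,3-dihydro-1-benzofuran-3-yl]acetate (trans)
Conditions: 10 (10 equiv), TMSOTf (20 mol %), MeNO2–CH2Cl2, −20 °C → rt; Et3N quench
Reagents that add atoms: 1,2-dimethoxybenzene, COc1ccccc1OC
Why: Proposed new method: silylation of the ester carbonyl polarises the C2–C9 bond, already weakened by ring strain and by the O1 lone pair, so that C2 becomes an incipient oxocarbenium carbon which C4 of veratrole attacks from the face opposite the departing C9 (inversion at C2, C3 untouched, hence trans), after which the proton lost from the arenium ion quenches the silyl ketene acetal and returns the catalyst; the closest known reaction types are the silyl-triflate-promoted opening of ring-fused 2-alkoxycyclopropane monoesters with capture by indoles and other π-nucleophiles, and the Friedel–Crafts opening of aryl/diester donor–acceptor cyclopropanes by electron-rich arenes, neither of which has been shown for an aryloxy donor derived from a benzofuran; because the ethyl ester cannot leave as a cation, any reversible C2–O1 ionisation of the product can only re-close to the more stable trans isomer.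

Step 7
Reactants: 11 ethyl 2-[(2R,3R)-5-bromo-2-(3,4-dimethoxyphenyl)-7-(methylsulfonyloxy)-2,3-dihydro-1-benzofuran-3-yl]acetate
Product: 12 2-[(2R,3R)-5-bromo-2-(3,4-dimethoxyphenyl)-7-(methylsulfonyloxy)-2,3-dihydro-1-benzofuran-3-yl]acetic acid
Conditions: LiOH·H2O, THF–H2O, 0 °C → rt; cold 1 M HCl to pH 3
Reagents that add atoms: lithium hydroxide, [Li+].[OH-]
Why: Acyl-oxygen saponification of an unhindered primary-alkyl ester is much faster than S–O cleavage of an aryl mesylate, the acidic position is C9 and not a stereocentre, and no ionising acid touches the labile C2–O1 bond.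

Step 8
Reactants: 12 2-[(2R,3R)-5-bromo-2-(3,4-dimethoxyphenyl)-7-(methylsulfonyloxy)-2,3-dihydro-1-benzofuran-3-yl]acetic acid
Product: 15 [(2R,3S)-5-bromo-2-(3,4-dimethoxyphenyl)-3-(hydroxymethyl)-2,3-dihydro-1-benzofuran-7-yl] methanesulfonate, via thiohydroxamate ester 13 (not isolated), via primary hydroperoxide 14 (not isolated)
Conditions: 1-hydroxypyridine-2(1H)-thione, DCC, CH2Cl2, 0 °C, dark; then t-BuSH, O2 (1 atm), PhMe, W lamp, 10 °C; then P(OMe)3, rt
Reagents that add atoms: dioxygen, O=O
Why: In this Barton decarboxylative oxygenation, light-induced N–O homolysis releases CO2 and the primary C9 radical, which O2 traps at near diffusion rate (faster than C3–C2 β-scission or a neophyl-type aryl shift), the thiol carries the chain, phosphite reduces the hydroperoxide, and C3 is not part of the radical so its configuration is kept (the descriptor changes to S only through CIP priorities).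

Step 9
Reactants: 15 [(2R,3S)-5-bromo-2-(3,4-dimethoxyphenyl)-3-(hydroxymethyl)-2,3-dihydro-1-benzofuran-7-yl] methanesulfonate; 16 methyl acrylate
Product: 17 methyl (E)-3-[(2R,3S)-2-(3,4-dimethoxyphenyl)-3-(hydroxymethyl)-7-(methylsulfonyloxy)-2,3-dihydro-1-benzofuran-5-yl]prop-2-enoate
Conditions: 16 (3 equiv), Pd(OAc)2 (5 mol %), P(o-tol)3 (12 mol %), Et3N, DMF, 100 °C
Reagents that add atoms: methyl acrylate, C=CC(=O)OC
Why: In this Mizoroki–Heck reaction, oxidative addition takes place at the unhindered C5–Br bond only (aryl mesylates are inert to this catalyst), and syn insertion followed by syn β-hydride elimination gives the E-cinnamate, with the free primary alcohol as a spectator.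

Step 10
Reactants: 17 methyl (E)-3-[(2R,3S)-2-(3,4-dimethoxyphenyl)-3-(hydroxymethyl)-7-(methylsulfonyloxy)-2,3-dihydro-1-benzofuran-5-yl]prop-2-enoate
Product: 18 (E)-3-[(2R,3S)-2-(3,4-dimethoxyphenyl)-7-hydroxy-3-(hydroxymethyl)-2,3-dihydro-1-benzofuran-5-yl]prop-2-enoic acid (target)
Conditions: 2 M aq NaOH, 1,4-dioxane, 60 °C, Ar; cold 1 M HCl to pH 3
Reagents that add atoms: sodium hydroxide, [Na+].[OH-]
Why: Warm hydroxide saponifies the methyl ester and cleaves the aryl mesylate at sulfur in one operation, an alcohol-free medium avoids formation of a methylating sulfonate ester, and neither C2–H nor C3–H is acidic while the 2-aryl ring has no free para-hydroxyl for a quinone-methide ring opening, so both stereocentres persist.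

Compound list
1 | 5-bromo-2-hydroxy-3-methoxybenzaldehyde | COc1cc(Br)cc(C=O)c1O | starting material
2 | ethyl bromoacetate | CCOC(=O)CBr | starting material
3 | ethyl 2-(4-bromo-2-formyl-6-methoxyphenoxy)acetate | CCOC(=O)COc1c(C=O)cc(Br)cc1OC | intermediate
4 | 2-(4-bromo-2-formyl-6-methoxyphenoxy)acetic acid | OC(=O)COc1c(C=O)cc(Br)cc1OC | intermediate
5 | 5-bromo-7-methoxybenzofuran | COc1cc(Br)cc2ccoc12 | intermediate
6 | 5-bromobenzofuran-7-ol | Oc1cc(Br)cc2ccoc12 | intermediate
7 | 5-bromobenzofuran-7-yl methanesulfonate | CS(=O)(=O)Oc1cc(Br)cc2ccoc12 | intermediate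
8 | ethyl diazoacetate | CCOC(=O)C=[N+]=[N-] | starting material
9 | ethyl (1S,1aS,6bR)-5-bromo-3-(methylsulfonyloxy)-1a,6b-dihydro-1H-cyclopropa[b][1]benzofuran-1-carboxylate | CCOC(=O)[C@@H]1[C@H]2Oc3c(OS(C)(=O)=O)cc(Br)cc3[C@@H]12 | intermediate
10 | 1,2-dimethoxybenzene | COc1ccccc1OC | starting material
11 | ethyl 2-[(2R,3R)-5-bromo-2-(3,4-dimethoxyphenyl)-7-(methylsulfonyloxy)-2,3-dihydro-1-benzofuran-3-yl]acetate | COc1ccc([C@@H]2Oc3c(OS(C)(=O)=O)cc(Br)cc3[C@H]2CC(=O)OCC)cc1OC | intermediate
12 | 2-[(2R,3R)-5-bromo-2-(3,4-dimethoxyphenyl)-7-(methylsulfonyloxy)-2,3-dihydro-1-benzofuran-3-yl]acetic acid | COc1ccc([C@@H]2Oc3c(OS(C)(=O)=O)cc(Br)cc3[C@H]2CC(=O)O)cc1OC | intermediate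
13 | 2-thioxopyridin-1(2H)-yl 2-[(2R,3R)-5-bromo-2-(3,4-dimethoxyphenyl)-7-(methylsulfonyloxy)-2,3-dihydro-1-benzofuran-3-yl]acetate | COc1ccc([C@@H]2Oc3c(OS(C)(=O)=O)cc(Br)cc3[C@H]2CC(=O)ON4C=CC=CC4=S)cc1OC | intermediate
14 | [(2R,3S)-5-bromo-2-(3,4-dimethoxyphenyl)-3-(hydroperoxymethyl)-2,3-dihydro-1-benzofuran-7-yl] methanesulfonate | COc1ccc([C@@H]2Oc3c(OS(C)(=O)=O)cc(Br)cc3[C@H]2COO)cc1OC | intermediate
15 | [(2R,3S)-5-bromo-2-(3,4-dimethoxyphenyl)-3-(hydroxymethyl)-2,3-dihydro-1-benzofuran-7-yl] methanesulfonate | COc1ccc([C@@H]2Oc3c(OS(C)(=O)=O)cc(Br)cc3[C@H]2CO)cc1OC | intermediate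
16 | methyl acrylate | C=CC(=O)OC | starting material
17 | methyl (E)-3-[(2R,3S)-2-(3,4-dimethoxyphenyl)-3-(hydroxymethyl)-7-(methylsulfonyloxy)-2,3-dihydro-1-benzofuran-5-yl]prop-2-enoate | COc1ccc([C@@H]2Oc3c(OS(C)(=O)=O)cc(/C=C/C(=O)OC)cc3[C@H]2CO)cc1OC | intermediate
18 | (E)-3-[(2R,3S)-2-(3,4-dimethoxyphenyl)-7-hydroxy-3-(hydroxymethyl)-2,3-dihydro-1-benzofuran-5-yl]prop-2-enoic acid | COc1ccc([C@@H]2Oc3c(O)cc(/C=C/C(=O)O)cc3[C@H]2CO)cc1OC | target

Total step count: 10. Longest linear sequence: 10 steps (1 → 18); compounds 2, 8, 10 and 16 are bought.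

Steps most likely to fail

Step 6 (Proposed new method).
- Once C2–C9 has opened, the C2 oxocarbenium ion may lose H3. The ring then re-aromatises and both stereocentres are lost.
- The single ester and a donor oxygen weakened by bromide and mesylate may make the opening sluggish.
- Prolonged acid may ionise C2–O1 of the product and let a second veratrole add.
- The fallback sets out from 9 and comes back at 11, and it separates ring opening from C–C bond formation using known reactions. Acid-catalysed ethanolysis (cat. H2SO4, EtOH, 50 °C) is the established solvolytic opening of 2-oxycyclopropane esters. The solvent traps C2 at high concentration, which would give ethyl 2-[(2R,3R)-5-bromo-2-ethoxy-7-(methylsulfonyloxy)-2,3-dihydro-1-benzofuran-3-yl]acetate F1.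
- The known BF3·OEt2-mediated coupling of acetals with potassium aryltrifluoroborates would follow, here with commercial potassium (3,4-dimethoxyphenyl)trifluoroborate in MeCN at 0 °C. It would replace ethoxide by the aryl group anti to the C3 side chain and give 11.

Step 5.
- The electron-poor benzofuran may capture the carbene too slowly, so that carbene dimerisation consumes the diazo ester.
- Facial discrimination by the ligand may be insufficient or of the opposite sense.
- The fallback sets out from 7 (with 8) and comes back at 9, and it moves stereocontrol from the catalyst to a separation. Achiral Rh2(OAc)4-catalysed cyclopropanation would give the exo adduct as the racemate. That racemate is 9 together with its mirror image, ethyl (1R,1aR,6bS)-5-bromo-3-(methylsulfonyloxy)-1a,6b-dihydro-1H-cyclopropa[b][1]benzofuran-1-carboxylate F2.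
- Preparative supercritical-fluid chromatography on a polysaccharide chiral phase would deliver 9.

Step 8.
- The C9 radical may take hydrogen from the thiol before it meets oxygen, which amounts to reduction.
- It may recombine with the thiopyridyl group, or it may fragment through C3–C2 scission.
- The light-sensitive thiohydroxamate may decompose before use.
- The fallback sets out from 12 and comes back at 15, and it traps the radical on boron instead of oxygen. Esterification with N-hydroxyphthalimide (DIC, cat. DMAP, CH2Cl2) would give 1,3-dioxoisoindolin-2-yl 2-[(2R,3R)-5-bromo-2-(3,4-dimethoxyphenyl)-7-(methylsulfonyloxy)-2,3-dihydro-1-benzofuran-3-yl]acetate F3.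
- Blue-light decarboxylative borylation with bis(catecholato)diboron in DMAc, then pinacol/Et3N, would give [(2R,3R)-5-bromo-2-(3,4-dimethoxyphenyl)-3-[(4,4,5,5-tetramethyl-1,3,2-dioxaborolan-2-yl)methyl]-2,3-dihydro-1-benzofuran-7-yl] methanesulfonate F4.
- Oxidation with NaBO3 in THF–H2O would convert C9–B into C9–OH and give 15.

Further compounds
F1 | step 6 | ethyl 2-[(2R,3R)-5-bromo-2-ethoxy-7-(methylsulfonyloxy)-2,3-dihydro-1-benzofuran-3-yl]acetate | CCO[C@@H]1Oc2c(OS(C)(=O)=O)cc(Br)cc2[C@H]1CC(=O)OCC
F2 | step 5 | ethyl (1R,1aR,6bS)-5-bromo-3-(methylsulfonyloxy)-1a,6b-dihydro-1H-cyclopropa[b][1]benzofuran-1-carboxylate | CCOC(=O)[C@H]1[C@@H]2Oc3c(OS(C)(=O)=O)cc(Br)cc3[C@H]12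
F3 | step 8 | 1,3-dioxoisoindolin-2-yl 2-[(2R,3R)-5-bromo-2-(3,4-dimethoxyphenyl)-7-(methylsulfonyloxy)-2,3-dihydro-1-benzofuran-3-yl]acetate | COc1ccc([C@@H]2Oc3c(OS(C)(=O)=O)cc(Br)cc3[C@H]2CC(=O)ON4C(=O)c5ccccc5C4=O)cc1OC
F4 | step 8 | [(2R,3R)-5-bromo-2-(3,4-dimethoxyphenyl)-3-[(4,4,5,5-tetramethyl-1,3,2-dioxaborolan-2-yl)methyl]-2,3-dihydro-1-benzofuran-7-yl] methanesulfonate | COc1ccc([C@@H]2Oc3c(OS(C)(=O)=O)cc(Br)cc3[C@H]2CB4OC(C)(C)C(C)(C)O4)cc1OC
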